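## Retrosynthetic overview

1. The target comes from bicyclic diol by diacetylation. The tetrahydrofuran ring is formed last, by 5-exo attack of the C12 tertiary OH on C6 of a cis-5,6-epoxide. This inverts C6 and frees the 5-OH.
2. The late coupling forms C7–C8. It is an anti-aldol between the dianion of (R)-2-chloro-4-hydroxy-4-[(Z)-oct-2-enyl]cyclopent-2-enone (C8–C20) and methyl (5R,6R)-5,6-epoxy-7-oxoheptanoate (C1–C7).
3. The carbocycle is present from the start as (S)-4-hydroxycyclopentenone. C12 is set by 1,2-addition of an acetate enolate anti to the OTBS group, and the chain by a Z-Wittig reaction with the hexyl ylide. C9 is then oxidised, and Cl enters through an epoxy ketone and HCl.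
4. The epoxy aldehyde comes from hex-5-ynoic acid and CH2O, then Lindlar reduction, Sharpless epoxidation of the Z-allylic alcohol with L-(+)-DET, and oxidation.

Assumption: (S)-4-hydroxycyclopent-2-enone is bought enantiopure. Positions are given in prostanoid numbering (C1 is the ester carbon, C8–C12 the carbocycle, C20 the chain methyl).

## Route

**Step 1**
Reactants: 1 (S)-4-hydroxycyclopent-2-en-1-one
Product: 2 (S)-4-[(tert-butyldimethylsilyl)oxy]cyclopent-2-en-1-one
Conditions: TBSCl, imidazole, CH2Cl2, 0 °C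
Reagents that add atoms: tert-butyldimethylsilyl chloride, CC(C)(C)[Si](C)(C)Cl
Why: Standard silylation under mild base gives a bulky group that will shield one ring face, and the stereocentre is untouched.

**Step 2**
Reactants: 2 (S)-4-(TBSO)cyclopent-2-en-1-one; 3 ethyl acetate
Product: 5 ethyl 2-[(1S,4S)-4-(TBSO)-1-hydroxycyclopent-2-en-1-yl]acetate (OH cis to OTBS), via lithium enolate of ethyl acetate 4 (not isolated)
Conditions: LDA, 3, THF, −78 °C; then 2, −78 °C, 30 min; AcOH quench at −78 °C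
Reagents that add atoms: none
Why: Kinetic aldol-type 1,2-addition of the ester enolate takes place on the carbonyl face anti to the silyloxy group and sets the future C12, and the minor epimer is removed by chromatography.

**Step 3**
Reactants: 5 β-hydroxy ester
Product: 6 ethyl 2-[(1S,4S)-4-(TBSO)-1-(triethylsilyloxy)cyclopent-2-en-1-yl]acetate
Conditions: TESOTf, 2,6-lutidine, CH2Cl2, −78 → 0 °C
Reagents that add atoms: triethylsilyl triflate, CC[Si](CC)(CC)OS(=O)(=O)C(F)(F)F
Why: Silyl triflate silylation of the tertiary carbinol blocks retro-aldol cleavage in the next two steps.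

**Step 4**
Reactants: 6 bis-silyl ester
Product: 7 2-[(1S,4S)-4-(TBSO)-1-(TESO)cyclopent-2-en-1-yl]acetaldehyde
Conditions: DIBAL-H (1.1 equiv), toluene, −78 °C; aq. Rochelle salt
Reagents that add atoms: none
Why: Partial ester reduction stops at the stable aluminium hemiacetal at −78 °C and gives the aldehyde on work-up.

**Step 5**
Reactants: 8 1-bromohexane
Product: 9 hexyltriphenylphosphonium bromide
Conditions: PPh3, MeCN, reflux
Reagents that add atoms: triphenylphosphine, c1ccc(cc1)P(c1ccccc1)c1ccccc1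
Why: SN2 quaternisation of PPh3 by a primary bromide.

**Step 6**
Reactants: 9 hexyltriphenylphosphonium bromide; 7 aldehyde
Product: 11 (1R,4S)-4-(TBSO)-1-[(Z)-oct-2-en-1-yl]-1-(TESO)cyclopent-2-ene, via hexylidenetriphenylphosphorane 10 (not isolated)
Conditions: 9, NaHMDS, THF, 0 °C; then 7, −78 °C → rt
Reagents that add atoms: none
Why: A Wittig reaction of a non-stabilised ylide under lithium-free conditions gives the C14=C15 Z-olefin under kinetic control.

**Step 7**
Reactants: 11 bis-silyl ether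
Product: 12 (1R,4S)-1-[(Z)-oct-2-en-1-yl]cyclopent-2-ene-1,4-diol (cis-diol)
Conditions: TBAF (3 equiv), THF, 0 °C → rt
Reagents that add atoms: none
Why: Fluoride cleaves both silyl ethers and no stereocentre is involved.

**Step 8**
Reactants: 12 cis-diol
Product: 13 (1S,2R,4S,5S)-2-[(Z)-oct-2-en-1-yl]-6-oxabicyclo[3.1.0]hexane-2,4-diol (epoxide O on the face of both OH groups)
Conditions: VO(acac)2 (2 mol %), t-BuOOH, CH2Cl2, 0 °C
Reagents that add atoms: tert-butyl hydroperoxide, CC(C)(C)OO
Why: Hydroxyl-directed vanadium epoxidation oxidises only the doubly allylic ring olefin, syn to the OH groups, leaves the chain Z-olefin alone and avoids base that could racemise C12 by retro-aldol.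

**Step 9**
Reactants: 13 epoxy diol
Product: 14 (1R,4R,5S)-4-hydroxy-4-[(Z)-oct-2-en-1-yl]-6-oxabicyclo[3.1.0]hexan-2-one
Conditions: TPAP (5 mol %), NMO, 4 Å MS, CH2Cl2, 0 °C → rt
Reagents that add atoms: none
Why: Ley–Griffith oxidation converts the only secondary alcohol (C9) to the ketone under near-neutral conditions.

**Step 10**
Reactants: 14 epoxy ketone
Product: 16 (R)-2-chloro-4-hydroxy-4-[(Z)-oct-2-en-1-yl]cyclopent-2-en-1-one, via (2S,3R,4R)-2-chloro-3,4-dihydroxy-4-[(Z)-oct-2-en-1-yl]cyclopentan-1-one 15 (not isolated)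
Conditions: HCl (4 M in dioxane, 2 equiv), CHCl3, 0 °C → rt
Reagents that add atoms: hydrogen chloride, Cl
Why: Chloride opens the protonated α,β-epoxy ketone at the α-carbon because C11 is neopentyl, and the chlorohydrin dehydrates to the 2-chloroenone, as in the preparation of 4-chloro-Δ4-3-keto steroids.

**Step 11**
Reactants: 17 hex-5-ynoic acid; 18 formaldehyde (used as paraformaldehyde)
Product: 20 7-hydroxyhept-5-ynoic acid, via dilithium hex-5-ynoate acetylide 19 (not isolated)
Conditions: n-BuLi (2.1 equiv), THF, −78 → 0 °C; (CH2O)n, 0 °C → rt; aq. HCl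
Reagents that add atoms: none
Why: In the carboxylate/acetylide dianion only the acetylide carbon is nucleophilic, so hydroxymethylation installs C7.

**Step 12**
Reactants: 20 7-hydroxyhept-5-ynoic acid
Product: 21 methyl 7-hydroxyhept-5-ynoate
Conditions: MeOH, H2SO4 (cat.), rt
Reagents that add atoms: methanol, CO
Why: Fischer esterification, which the propargylic alcohol survives.

**Step 13**
Reactants: 21 methyl 7-hydroxyhept-5-ynoate
Product: 22 methyl (Z)-7-hydroxyhept-5-enoate
Conditions: H2 (1 atm), Lindlar Pd, quinoline, EtOAc, rt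
Reagents that add atoms: none
Why: Lindlar semihydrogenation adds H2 syn and gives the Z-allylic alcohol.

**Step 14**
Reactants: 22 methyl (Z)-7-hydroxyhept-5-enoate
Product: 23 methyl 4-[(2R,3S)-3-(hydroxymethyl)oxiran-2-yl]butanoate (cis-epoxide; 5R,6S)
Conditions: Ti(OiPr)4 (10 mol %), L-(+)-DET (12 mol %), t-BuOOH, 4 Å MS, CH2Cl2, −20 °C
Reagents that add atoms: tert-butyl hydroperoxide, CC(C)(C)OO
Why: Sharpless asymmetric epoxidation with L-(+)-tartrate gives the 2S carbinol-side epoxide carbon, hence (5R,6S) from the Z-olefin, and the somewhat lower ee typical of Z-substrates is corrected in step 16.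

**Step 15**
Reactants: 23 cis-epoxy alcohol
Product: 24 methyl 4-[(2R,3R)-3-formyloxiran-2-yl]butanoate (cis; same spatial arrangement)
Conditions: TEMPO (10 mol %), PhI(OAc)2, CH2Cl2, rt; used at once
Reagents that add atoms: none
Why: Oxoammonium oxidation without base stops at the aldehyde and does not epimerise the cis-epoxy aldehyde.

**Step 16**
Reactants: 16 (R)-chloro hydroxy enone; 24 cis-epoxy aldehyde
Product: 26 methyl 4-[(2R,3S)-3-{(S)-[(1S,5R)-3-chloro-5-hydroxy-5-[(Z)-oct-2-en-1-yl]-2-oxocyclopent-3-en-1-yl](hydroxy)methyl}oxiran-2-yl]butanoate (5R,6S,7S,8S,12R), via dilithium alkoxide–dienolate of 16 25 (not isolated)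
Conditions: 16 added to LDA (2.1 equiv), THF, −78 °C, 45 min; then 24, −78 °C, 30 min; AcOH at −78 °C
Reagents that add atoms: none
Why: In this aldol addition of a cyclic E(O)-lithium enolate, attack anti to the octenyl chain (syn to the lithium alkoxide) sets 8S, the Zimmerman–Traxler chair gives 7,8-anti and the Cornforth/polar Felkin–Anh bias of the cis-epoxy aldehyde gives 6,7-anti (7S), so all three reinforce; the alkoxide at C12 also prevents β-elimination, and adducts of the minor enantiomer of 24 are diastereomers removed by chromatography.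

**Step 17**
Reactants: 26 epoxy diol aldol
Product: 28 methyl (5R)-5-acetoxy-5-[(2S,3S,3aS,6aR)-3-acetoxy-5-chloro-6a-[(Z)-oct-2-en-1-yl]-4-oxo-3,3a,4,6a-tetrahydro-2H-cyclopenta[b]furan-2-yl]pentanoate (target), via the corresponding 5,7-diol 27 (not isolated)
Conditions: CSA (10 mol %), CH2Cl2, 0 °C; then pyridine, Ac2O, DMAP (cat.), 0 °C, same flask
Reagents that add atoms: acetic anhydride, CC(=O)OC(C)=O
Why: Acid-catalysed 5-exo-tet opening of the 4,5-epoxy alcohol by the C12 OH inverts C6 (to 6S), keeps 5R and closes the cis-fused ring with both substituents on the convex face, and immediate acetylation caps both alcohols before δ-lactonisation or β-elimination can occur.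

## Compound list

1 | (S)-4-hydroxycyclopent-2-en-1-one | O=C1C=C[C@@H](O)C1 | starting material
2 | (S)-4-[(tert-butyldimethylsilyl)oxy]cyclopent-2-en-1-one | O=C1C=C[C@@H](O[Si](C)(C)C(C)(C)C)C1 | intermediate
3 | ethyl acetate | CCOC(C)=O | starting material
4 | lithium enolate of ethyl acetate | [Li+].C=C([O-])OCC | intermediate
5 | ethyl 2-[(1S,4S)-4-(TBSO)-1-hydroxycyclopent-2-en-1-yl]acetate | CCOC(=O)C[C@]1(O)C=C[C@@H](O[Si](C)(C)C(C)(C)C)C1 | intermediate
6 | ethyl 2-[(1S,4S)-4-(TBSO)-1-(TESO)cyclopent-2-en-1-yl]acetate | CCOC(=O)C[C@]1(O[Si](CC)(CC)CC)C=C[C@@H](O[Si](C)(C)C(C)(C)C)C1 | intermediate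
7 | 2-[(1S,4S)-4-(TBSO)-1-(TESO)cyclopent-2-en-1-yl]acetaldehyde | O=CC[C@]1(O[Si](CC)(CC)CC)C=C[C@@H](O[Si](C)(C)C(C)(C)C)C1 | intermediate
8 | 1-bromohexane | CCCCCCBr | starting material
9 | hexyltriphenylphosphonium bromide | CCCCCC[P+](c1ccccc1)(c1ccccc1)c1ccccc1.[Br-] | intermediate
10 | hexylidenetriphenylphosphorane | CCCCCC=P(c1ccccc1)(c1ccccc1)c1ccccc1 | intermediate
11 | (1R,4S)-4-(TBSO)-1-[(Z)-oct-2-en-1-yl]-1-(TESO)cyclopent-2-ene | CCCCC/C=C\C[C@]1(O[Si](CC)(CC)CC)C=C[C@@H](O[Si](C)(C)C(C)(C)C)C1 | intermediate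
12 | (1R,4S)-1-[(Z)-oct-2-en-1-yl]cyclopent-2-ene-1,4-diol | CCCCC/C=C\C[C@]1(O)C=C[C@@H](O)C1 | intermediate
13 | (1S,2R,4S,5S)-2-[(Z)-oct-2-en-1-yl]-6-oxabicyclo[3.1.0]hexane-2,4-diol | CCCCC/C=C\C[C@]1(O)[C@H]2O[C@H]2[C@@H](O)C1 | intermediate
14 | (1R,4R,5S)-4-hydroxy-4-[(Z)-oct-2-en-1-yl]-6-oxabicyclo[3.1.0]hexan-2-one | CCCCC/C=C\C[C@]1(O)[C@H]2O[C@H]2C(=O)C1 | intermediate
15 | (2S,3R,4R)-2-chloro-3,4-dihydroxy-4-[(Z)-oct-2-en-1-yl]cyclopentan-1-one | CCCCC/C=C\C[C@]1(O)[C@@H](O)[C@H](Cl)C(=O)C1 | intermediate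
16 | (R)-2-chloro-4-hydroxy-4-[(Z)-oct-2-en-1-yl]cyclopent-2-en-1-one | CCCCC/C=C\C[C@]1(O)C=C(Cl)C(=O)C1 | intermediate
17 | hex-5-ynoic acid | C#CCCCC(=O)O | starting material
18 | formaldehyde (paraformaldehyde) | C=O | starting material
19 | dilithium hex-5-ynoate acetylide | [Li+].[Li+].[C-]#CCCCC(=O)[O-] | intermediate
20 | 7-hydroxyhept-5-ynoic acid | OCC#CCCCC(=O)O | intermediate
21 | methyl 7-hydroxyhept-5-ynoate | COC(=O)CCCC#CCO | intermediate
22 | methyl (Z)-7-hydroxyhept-5-enoate | COC(=O)CCC/C=C\CO | intermediate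
23 | methyl 4-[(2R,3S)-3-(hydroxymethyl)oxiran-2-yl]butanoate | COC(=O)CCC[C@H]1O[C@H]1CO | intermediate
24 | methyl 4-[(2R,3R)-3-formyloxiran-2-yl]butanoate | COC(=O)CCC[C@H]1O[C@H]1C=O | intermediate
25 | dilithium alkoxide–dienolate of 16 | [Li+].[Li+].CCCCC/C=C\C[C@]1([O-])C=C(Cl)C([O-])=C1 | intermediate
26 | aldol adduct (5R,6S,7S,8S,12R), 5,6-cis-epoxide, 7-OH, 12-OH | CCCCC/C=C\C[C@]1(O)C=C(Cl)C(=O)[C@H]1[C@H](O)[C@@H]2O[C@@H]2CCCC(=O)OC | intermediate
27 | methyl (5R)-5-[(2S,3S,3aS,6aR)-5-chloro-3-hydroxy-6a-[(Z)-oct-2-en-1-yl]-4-oxo-3,3a,4,6a-tetrahydro-2H-cyclopenta[b]furan-2-yl]-5-hydroxypentanoate | CCCCC/C=C\C[C@]12C=C(Cl)C(=O)[C@H]1[C@H](O)[C@H]([C@@H](CCCC(=O)OC)O)O2 | intermediate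
28 | CNP0318775.1 (5R,6S,7S,8S,12R) | CCCCC/C=C\C[C@]12C=C(Cl)C(=O)[C@H]1[C@H](OC(C)=O)[C@H]([C@@H](CCCC(=O)OC)OC(C)=O)O2 | target

## Step count and risks

Total step count: 17.
Longest linear sequence: 11 steps (1, 2, 3, 4, 6, 7, 8, 9, 10, 16, 17).

### Steps most likely to fail

**Step 16 (dianion aldol).** The risks are attack of LDA on the chloroenone, retro-aldol cleavage, and incomplete control at C7 and C8.

The fallback sets out from 16 (with 24) and comes back at 27. It replaces the unprotected lithium dianion by soft enolisation of a protected carbinol and a closed boron transition state.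
- TMSCl/imidazole converts 16 into (R)-2-chloro-4-[(Z)-oct-2-en-1-yl]-4-(trimethylsilyloxy)cyclopent-2-en-1-one F3.
- c-Hex2BCl/Et3N (Et2O, 0 → −78 °C) gives its dicyclohexylboron dienolate F4.
- F4 adds to 24 at −78 °C through a tight chair, giving the anti product on the face anti to the octenyl chain. After a pH 7 work-up this is the 12-O-TMS aldol adduct F5.
- Under the CSA conditions of step 17, with a trace of MeOH, F5 loses the TMS group and cyclises to 27.

**Step 17 (epoxide-opening cyclisation).** The risks are 6-endo opening at C5, participation of the ester carbonyl, and δ-lactone formation.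

The fallback sets out from 22 and 16 and comes back at 28. It closes the ring by halo-etherification of an olefin instead of opening an epoxide.
- MnO2 oxidation of 22 with Z→E equilibration gives methyl (E)-7-oxohept-5-enoate F6.
- The dianion 25 of 16 adds to F6 as in step 16 and gives the (7R,8S,12R) allylic alcohol aldol adduct F7.
- I2/NaHCO3 in MeCN at 0 °C effects 5-exo iodoetherification. Addition across the E-olefin is anti, and the new C6 substituent ends up cis to the allylic 7-OH on the convex face. The product is the (5S)-5-iodo bicyclic ether F8.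
- Ac2O/pyridine gives its 7-acetate F9.
- AgOAc in wet AcOH displaces iodide through the 7-acetoxy-derived dioxanylium ion, with a single inversion to 5R. This gives the 5-hydroxy 7-acetate F10, together with its acyl-migrated isomer.
- Ac2O/pyridine converts both isomers into 28.

**Step 2 (enolate 1,2-addition).** The risks are enolisation with loss of OTBS, 1,4-addition, and modest facial selectivity.

The fallback sets out from 2 and comes back at 12. It builds the chain by allylation and olefin metathesis instead of aldol, reduction and Wittig.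
- AllylMgBr/CeCl3 (THF, −78 °C) is non-basic and adds strictly 1,2. It adds anti to OTBS and gives (1R,4S)-1-allyl-4-[(tert-butyldimethylsilyl)oxy]cyclopent-2-en-1-ol F1.
- Z-selective cross-metathesis with hept-1-ene (cyclometalated Ru nitrato catalyst, THF, 35 °C) gives (1R,4S)-4-[(tert-butyldimethylsilyl)oxy]-1-[(Z)-oct-2-en-1-yl]cyclopent-2-en-1-ol F2.
- TBAF converts F2 into 12.

## Further compounds

F1 | step 2 | (1R,4S)-1-allyl-4-[(tert-butyldimethylsilyl)oxy]cyclopent-2-en-1-ol | C=CC[C@]1(O)C=C[C@@H](O[Si](C)(C)C(C)(C)C)C1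
F2 | step 2 | (1R,4S)-4-[(tert-butyldimethylsilyl)oxy]-1-[(Z)-oct-2-en-1-yl]cyclopent-2-en-1-ol | CCCCC/C=C\C[C@]1(O)C=C[C@@H](O[Si](C)(C)C(C)(C)C)C1
F3 | step 16 | (R)-2-chloro-4-[(Z)-oct-2-en-1-yl]-4-(trimethylsilyloxy)cyclopent-2-en-1-one | CCCCC/C=C\C[C@]1(O[Si](C)(C)C)C=C(Cl)C(=O)C1
F4 | step 16 | dicyclohexylboron dienolate of F3 | CCCCC/C=C\C[C@]1(O[Si](C)(C)C)C=C(Cl)C(OB(C2CCCCC2)C2CCCCC2)=C1
F5 | step 16 | 12-O-TMS aldol adduct (5R,6S,7S,8S,12R) | CCCCC/C=C\C[C@]1(O[Si](C)(C)C)C=C(Cl)C(=O)[C@H]1[C@H](O)[C@@H]2O[C@@H]2CCCC(=O)OC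
F6 | step 17 | methyl (E)-7-oxohept-5-enoate | COC(=O)CCC/C=C/C=O
F7 | step 17 | (7R,8S,12R) allylic alcohol aldol adduct with 5E-olefin | CCCCC/C=C\C[C@]1(O)C=C(Cl)C(=O)[C@H]1[C@H](O)/C=C/CCCC(=O)OC
F8 | step 17 | (5S)-5-iodo bicyclic ether, 7-OH | CCCCC/C=C\C[C@]12C=C(Cl)C(=O)[C@H]1[C@H](O)[C@H]([C@H](CCCC(=O)OC)I)O2
F9 | step 17 | (5S)-5-iodo bicyclic ether, 7-acetate | CCCCC/C=C\C[C@]12C=C(Cl)C(=O)[C@H]1[C@H](OC(C)=O)[C@H]([C@H](CCCC(=O)OC)I)O2
F10 | step 17 | (5R)-5-hydroxy 7-acetate | CCCCC/C=C\C[C@]12C=C(Cl)C(=O)[C@H]1[C@H](OC(C)=O)[C@H]([C@@H](CCCC(=O)OC)O)O2
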